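## Retrosynthetic overview

1. The last disconnection is the C2–C3 bond of the propan-1-one chain (carbinol carbon to benzylic CH2). It gives the achiral α-hydroxy ketone 2-hydroxy-1-(7-methoxy-2,2-dimethyl-2H-chromen-6-yl)ethanone, used as a catalyst-bound zinc enediolate, and para-quinone methide, released in the flask from tert-butyl 4-hydroxybenzyl carbonate. This protecting-group-free step forms the bond, sets the only stereocentre and leaves both hydroxyls free.
2. Enabling feature: the ketone oxygen, the α-hydroxyl oxygen and the methoxy oxygen on C7 of the benzo ring form an O,O,O-chelate for zinc that gives the Z-enediolate at the carbinol carbon. The para-hydroxyl of the other benzene ring lets the benzyl electrophile exist as a quinone methide, whose 1,6-addition rearomatises that ring.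
3. The hydroxy ketone comes from 6-bromo-7-methoxy-2,2-dimethyl-2H-chromene by bromine–lithium exchange, acylation with a silyl-protected glycolic Weinreb amide and desilylation.
4. Ring order: both benzene rings are bought. The pyran ring of the chromene is the only ring made, in step 1, by Grignard addition to a salicylaldehyde, dehydration and oxa-6π electrocyclisation.
5. The carbonate donor comes in two steps from 4-(silyloxy)benzyl alcohol (Boc carbonate, then buffered desilylation).

Key step: step 6

Assumption: the silyl-protected glycolic Weinreb amide and 4-[(tert-butyldimethylsilyl)oxy]benzyl alcohol are treated as catalogue compounds, and the enediolate face left open by (R,R)-linked-BINOL is taken to be the one that leads to the (S)-ketol.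

## Route

Step 1
Reactants: 1 5-bromo-2-hydroxy-4-methoxybenzaldehyde; 2 (2-methylprop-1-en-1-yl)magnesium bromide
Product: 5 6-bromo-7-methoxy-2,2-dimethyl-2H-chromene, via diol 3 (not isolated), via ortho-quinone methide 4 (not isolated)
Conditions: 2 (2.5 equiv), THF, 0 °C to rt; aq. NH4Cl; crude in toluene, pyridinium p-toluenesulfonate (5 mol %), 60 °C
Reagents that add atoms: none
Why: After the first equivalent of Grignard reagent has formed the magnesium phenoxide, the second adds 1,2 to the aldehyde, and mild acid dehydrates the ortho-hydroxybenzyl allylic alcohol to an ortho-quinone methide that closes the pyran ring by oxa-6π electrocyclisation, a known route to 2,2-dimethyl-2H-chromenes in which the substitution pattern of 1 fixes the linear 6-bromo-7-methoxy arrangement and no stereocentre is formed.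

Step 2
Reactants: 5 6-bromo-7-methoxy-2,2-dimethyl-2H-chromene; 6 2-[(tert-butyldimethylsilyl)oxy]-N-methoxy-N-methylacetamide
Product: 8 2-[(tert-butyldimethylsilyl)oxy]-1-(7-methoxy-2,2-dimethyl-2H-chromen-6-yl)ethan-1-one, via aryllithium 7 (not isolated)
Conditions: n-BuLi (1.05 equiv), THF, −78 °C, 20 min; then 6 (1.2 equiv), −78 to −40 °C; AcOH quench
Reagents that add atoms: none
Why: Bromine–lithium exchange is faster than any deprotonation at −78 °C, and the aryllithium is acylated only once because the chelated tetrahedral adduct of the Weinreb amide survives until the quench (Weinreb ketone synthesis).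

Step 3
Reactants: 8 2-[(tert-butyldimethylsilyl)oxy]-1-(7-methoxy-2,2-dimethyl-2H-chromen-6-yl)ethan-1-one
Product: 9 2-hydroxy-1-(7-methoxy-2,2-dimethyl-2H-chromen-6-yl)ethan-1-one
Conditions: Bu4NF (1.2 equiv), AcOH (1.5 equiv), THF, 0 °C
Reagents that add atoms: none
Why: Fluoride cleaves the Si–O bond, and the acetic acid buffer keeps the α-hydroxy ketone from base-induced enolisation and aldol dimerisation (silyl ether deprotection).

Step 4
Reactants: 10 {4-[(tert-butyldimethylsilyl)oxy]phenyl}methanol
Product: 11 tert-butyl {4-[(tert-butyldimethylsilyl)oxy]phenyl}methyl carbonate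
Conditions: Boc2O (1.3 equiv), 4-(dimethylamino)pyridine (5 mol %), CH2Cl2, 0 °C to rt
Reagents that add atoms: di-tert-butyl dicarbonate (Boc2O), CC(C)(C)OC(=O)OC(=O)OC(C)(C)C
Why: Acyl-transfer catalysis by 4-(dimethylamino)pyridine converts the primary benzylic alcohol into the mixed tert-butyl carbonate and leaves the aryl silyl ether untouched.

Step 5
Reactants: 11 tert-butyl {4-[(tert-butyldimethylsilyl)oxy]phenyl}methyl carbonate
Product: 12 tert-butyl (4-hydroxyphenyl)methyl carbonate
Conditions: Bu4NF (1.1 equiv), AcOH (2 equiv), THF, −20 to 0 °C; pH 5 buffer work-up, product stored cold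
Reagents that add atoms: none
Why: Buffered fluoride removes the aryl silyl group, and acetic acid protonates the phenoxide faster than it can expel the benzylic carbonate, so the phenol should be released without quinone methide formation (silyl ether deprotection).

Step 6
Reactants: 9 2-hydroxy-1-(7-methoxy-2,2-dimethyl-2H-chromen-6-yl)ethan-1-one; 12 tert-butyl (4-hydroxyphenyl)methyl carbonate
Product: 15 Lespeflorin C7 [(2S)-2-hydroxy-3-(4-hydroxyphenyl)-1-(7-methoxy-2,2-dimethyl-2H-chromen-6-yl)propan-1-one], via zinc enediolate 13 (not isolated), via para-quinone methide 14 (not isolated)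
Conditions: Et2Zn (20 mol %), (R,R)-linked-BINOL [(R,R)-3,3''-[oxybis(methylene)]bis(1,1'-bi-2-naphthol), 5 mol %], 3 Å molecular sieves, THF, −20 °C, 12 (1.3 equiv) added over 6 h under an argon sweep; pH 7 buffer quench
Reagents that add atoms: none
Why: Proposed new method: ligand exchange places the phenol of 12 on zinc, the zinc phenoxide expels tert-butyl carbonate by 1,6-elimination to give para-quinone methide 14, and the carbonate loses CO2 to leave a zinc tert-butoxide that deprotonates chelated 9 to the Z-enediolate 13, so no external base is needed and only CO2 and tert-butanol are formed beside the product. The carbon of 13 then attacks the exocyclic CH2 of 14, which forms the C2–C3 bond of the chain and rearomatises the six-membered ring to the free phenol, and the resulting zinc phenoxide is protonated by the next molecule of 12 to close the cycle. The closest known reactions are the Et2Zn/linked-BINOL-catalysed direct asymmetric Michael addition of 2-hydroxy-2'-methoxyacetophenones to enones, here extended from a 1,4- to a 1,6-acceptor, and the 1,6-elimination of para-hydroxybenzyl carbonates used in self-immolative linkers. No ring is closed in this step. The single new stereocentre (C2) is controlled by the catalyst: the O,O,O-chelate (C7 methoxy oxygen, ketone oxygen, α-oxygen) fixes the enediolate geometry and the ligand shields one face, and since the (S,S)-ligand is known to give (2R)-ketols with enones, the (R,R)-ligand should give the (S)-ketol, with the mirror-image ligand to be used if the sense proves opposite. The step needs C- over O-alkylation, attack at the methylene terminus only, and capture of 14 before it oligomerises; these should be secured by the soft zinc-bound enediolate carbon, by aromatisation as the driving force, and by slow addition of 12 so that 14 forms only at the catalyst.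

## Compound list

1 | 5-bromo-2-hydroxy-4-methoxybenzaldehyde | COc1cc(O)c(C=O)cc1Br | starting material
2 | (2-methylprop-1-en-1-yl)magnesium bromide | CC(C)=C[Mg]Br | starting material
3 | 4-bromo-2-(1-hydroxy-3-methylbut-2-en-1-yl)-5-methoxyphenol (racemic diol) | COc1cc(O)c(cc1Br)C(O)C=C(C)C | intermediate (not isolated)
4 | 4-bromo-3-methoxy-6-(3-methylbut-2-en-1-ylidene)cyclohexa-2,4-dien-1-one (ortho-quinone methide) | O=C1C=C(OC)C(Br)=CC1=CC=C(C)C | intermediate (not isolated)
5 | 6-bromo-7-methoxy-2,2-dimethyl-2H-chromene | COc1cc2OC(C)(C)C=Cc2cc1Br | intermediate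
6 | 2-[(tert-butyldimethylsilyl)oxy]-N-methoxy-N-methylacetamide | CON(C)C(=O)CO[Si](C)(C)C(C)(C)C | starting material
7 | (7-methoxy-2,2-dimethyl-2H-chromen-6-yl)lithium | COc1cc2OC(C)(C)C=Cc2cc1[Li] | intermediate (not isolated)
8 | 2-[(tert-butyldimethylsilyl)oxy]-1-(7-methoxy-2,2-dimethyl-2H-chromen-6-yl)ethan-1-one | COc1cc2OC(C)(C)C=Cc2cc1C(=O)CO[Si](C)(C)C(C)(C)C | intermediate
9 | 2-hydroxy-1-(7-methoxy-2,2-dimethyl-2H-chromen-6-yl)ethan-1-one | COc1cc2OC(C)(C)C=Cc2cc1C(=O)CO | intermediate
10 | {4-[(tert-butyldimethylsilyl)oxy]phenyl}methanol | OCc1ccc(O[Si](C)(C)C(C)(C)C)cc1 | starting material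
11 | tert-butyl {4-[(tert-butyldimethylsilyl)oxy]phenyl}methyl carbonate | CC(C)(C)OC(=O)OCc1ccc(O[Si](C)(C)C(C)(C)C)cc1 | intermediate
12 | tert-butyl (4-hydroxyphenyl)methyl carbonate | CC(C)(C)OC(=O)OCc1ccc(O)cc1 | intermediate
13 | zinc (Z)-enediolate of 9, drawn as the bare five-membered zinc chelate (binaphtholate ligand on zinc not drawn) | COc1cc2OC(C)(C)C=Cc2cc1C1=CO[Zn]O1 | intermediate (not isolated)
14 | 4-methylidenecyclohexa-2,5-dien-1-one (para-quinone methide) | C=C1C=CC(=O)C=C1 | intermediate (not isolated)
15 | Lespeflorin C7, (2S)-2-hydroxy-3-(4-hydroxyphenyl)-1-(7-methoxy-2,2-dimethyl-2H-chromen-6-yl)propan-1-one | COc1cc2c(cc1C(=O)[C@@H](O)Cc1ccc(O)cc1)C=CC(C)(C)O2 | target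

## Step count and risks

Total step count: 6. Longest linear sequence: 4 steps (1 → 5 → 8 → 9 → 15); the donor branch (10 → 11 → 12) joins in step 6.

**Step 6 (proposed new method).** What may go wrong: oligomerisation of the quinone methide before the enediolate captures it, O-alkylation of the zinc alkoxide instead of C-alkylation, weak facial control because the acceptor does not bind zinc as an enone does, and retention of CO2 on zinc that stalls turnover.
Fallback with known chemistry, setting out from aryl bromide 5 and coming back at 15: commercial (2S)-2-hydroxy-3-(4-hydroxyphenyl)propanoic acid, the hydroxy acid that corresponds to L-tyrosine, is coupled with N,O-dimethylhydroxylamine hydrochloride (EDC·HCl, HOBt, N-methylmorpholine, CH2Cl2/DMF) to the Weinreb amide (2S)-2-hydroxy-3-(4-hydroxyphenyl)-N-methoxy-N-methylpropanamide F1. Both hydroxyls are silylated (TBSCl, imidazole, DMF) to (2S)-2-[(tert-butyldimethylsilyl)oxy]-3-{4-[(tert-butyldimethylsilyl)oxy]phenyl}-N-methoxy-N-methylpropanamide F2. Aryllithium 7, made from 5 as in step 2, is acylated by F2 at −78 °C to the ketone (2S)-2-[(tert-butyldimethylsilyl)oxy]-3-{4-[(tert-butyldimethylsilyl)oxy]phenyl}-1-(7-methoxy-2,2-dimethyl-2H-chromen-6-yl)propan-1-one F3. Buffered Bu4NF/AcOH then removes both silyl groups and should give 15 with the stereocentre taken from the chiral pool.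

**Step 5.** What may go wrong: 1,6-elimination of the carbonate from transient phenoxide during or after unmasking, followed by polymerisation of the quinone methide.
Fallback, setting out from 10 and coming back at 15: 10 is heated with sodium 4-methylbenzenesulfinate in aqueous formic acid. The benzylic hydroxyl should be replaced through the para-oxybenzyl cation and the aryl silyl ether hydrolysed in the same acidic medium (a little aqueous HCl completes it if needed), to give the crystalline sulfone 4-[(4-methylphenyl)sulfonylmethyl]phenol F4. This quinone methide precursor is made under acid, where no phenoxide can form, and carries no labile carbonate. F4 then replaces 12 in step 6, with Et2Zn (0.5 equiv per F4) added slowly as terminal base for the sulfinic acid, and 9 should be converted to 15 through the same intermediates 13 and 14.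

**Step 1.** What may go wrong: incomplete addition to the aldehyde deactivated by the magnesium phenoxide, and acid-induced oligomerisation during the dehydration.
Fallback, setting out from 1 and coming back at 5: 1 is heated with ethyl (triphenylphosphoranylidene)acetate in N,N-diethylaniline at reflux (Wittig reaction). The cinnamate ethyl (2E)-3-(5-bromo-2-hydroxy-4-methoxyphenyl)prop-2-enoate F5 should isomerise and lactonise in the same pot to 6-bromo-7-methoxy-2H-chromen-2-one F6. Excess MeMgBr in THF opens the lactone to the Z-diol 4-bromo-2-[(1Z)-3-hydroxy-3-methylbut-1-en-1-yl]-5-methoxyphenol F7. Mild acid (pyridinium p-toluenesulfonate, toluene) then cyclises F7 through the tertiary allylic cation to 5.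

## Further compounds

F1 | step 6 | (2S)-2-hydroxy-3-(4-hydroxyphenyl)-N-methoxy-N-methylpropanamide | CON(C)C(=O)[C@@H](O)Cc1ccc(O)cc1
F2 | step 6 | (2S)-2-[(tert-butyldimethylsilyl)oxy]-3-{4-[(tert-butyldimethylsilyl)oxy]phenyl}-N-methoxy-N-methylpropanamide | CON(C)C(=O)[C@@H](O[Si](C)(C)C(C)(C)C)Cc1ccc(O[Si](C)(C)C(C)(C)C)cc1
F3 | step 6 | (2S)-2-[(tert-butyldimethylsilyl)oxy]-3-{4-[(tert-butyldimethylsilyl)oxy]phenyl}-1-(7-methoxy-2,2-dimethyl-2H-chromen-6-yl)propan-1-one | COc1cc2c(cc1C(=O)[C@@H](O[Si](C)(C)C(C)(C)C)Cc1ccc(O[Si](C)(C)C(C)(C)C)cc1)C=CC(C)(C)O2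
F4 | step 5 | 4-[(4-methylphenyl)sulfonylmethyl]phenol | Cc1ccc(cc1)S(=O)(=O)Cc1ccc(O)cc1
F5 | step 1 | ethyl (2E)-3-(5-bromo-2-hydroxy-4-methoxyphenyl)prop-2-enoate | CCOC(=O)/C=C/c1cc(Br)c(OC)cc1O
F6 | step 1 | 6-bromo-7-methoxy-2H-chromen-2-one | COc1cc2OC(=O)C=Cc2cc1Br
F7 | step 1 | 4-bromo-2-[(1Z)-3-hydroxy-3-methylbut-1-en-1-yl]-5-methoxyphenol | COc1cc(O)c(cc1Br)/C=C\C(C)(C)O
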